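A direct plan would build on ring A: the diformyl (R)-acylphloroglucinol A1 would be benzylated and turned into the bis(bromomethyl) ketone A2, both arms would be extended with the ynone keto ester A3 to give the bis(keto ester) A4, and the two pyrone rings would be closed last to give the bis(pyrone) A5, before C5 methylation and debenzylation. Its weakest steps would be:
- the twofold Ph3PAuNTf2-catalysed pyrone closure of A4 to A5, which would have to run 6-endo on two hindered α-branched keto esters of one late intermediate;
- the iodination and MeZnCl coupling pair, two steps that would add only two methyl groups;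
- the benzyl protection with its final hydrogenolysis, two steps without gain in complexity that would expose both pyrones to H2 over Pd/C.

**Strategy.** Both CH2 bridges are cut at once. Each bridge carbon lies between two nucleophilic enol carbons, C3 of a hydroxypyrone and C3 or C5 of ring A, the retron of a Mannich–Michael union with formaldehyde equivalents and the likely biosynthetic origin of such bridges. In one flask the key step joins two finished pyrones to the (R)-acylphloroglucinol through two C1 units, forming four C–C bonds without protecting groups and giving the target directly. Each pyrone is closed beforehand from pentan-3-one and a malonyl unit, with its C5 methyl group in place, so late ring closure, halogenation, cross-coupling and benzyl ethers all disappear.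

Key step: step 4

Assumption: (R)-2-methylbutanoic acid of high enantiomeric purity is taken as a commercial starting material; the route neither forms nor breaks a bond at this carbon.

Step 1
Reactants: 1 pentan-3-one
Product: 2 3-(trimethylsilyloxy)pent-2-ene (E/Z mixture)
Conditions: Me3SiCl, Et3N, DMF, 80 °C; pentane/cold aq. NaHCO3 work-up; distillation
Reagents that add atoms: chlorotrimethylsilane, C[Si](C)(C)Cl
Why: Silyl enol ether formation under equilibrating conditions (enolisation by Et3N, O-silylation by Me3SiCl); the ketone is symmetrical, so only one regioisomer can form, and the E/Z ratio does not matter because this double bond becomes C5=C6 of the pyrone ring.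

Step 2
Reactants: 2 3-(trimethylsilyloxy)pent-2-ene; 3 malonyl dichloride
Product: 5 6-ethyl-4-hydroxy-5-methyl-2H-pyran-2-one, via 4-methyl-3,5-dioxoheptanoyl chloride 4 (not isolated)
Conditions: 3 (1.0 equiv), Et2O, −78 °C → rt; aqueous work-up; recrystallisation
Reagents that add atoms: none
Why: (3+3) Acylation–lactonisation of a silyl enol ether with malonyl dichloride, in which the enol carbon is acylated by one acid chloride with loss of Me3SiCl (C4–C5 bond) and the enol oxygen of the resulting 1,3-diketone 4 closes onto the second acid chloride (O1–C2 bond) to give the aromatic 4-hydroxy-2-pyrone, whose C5 methyl and C6 ethyl groups both come from pentan-3-one.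

Step 3
Reactants: 6 phloroglucinol; 7 (R)-2-methylbutanoic acid
Product: 9 (R)-2-methyl-1-(2,4,6-trihydroxyphenyl)butan-1-one, via (R)-2-methylbutanoyl chloride 8 (not isolated)
Conditions: 7, (COCl)2, cat. DMF, CH2Cl2, 0 °C → rt; then 6, AlCl3 (3.5 equiv), CH2Cl2/MeNO2, 0 °C → rt; cold 1 M HCl
Reagents that add atoms: none
Why: Friedel–Crafts acylation, in which the AlCl3-activated acid chloride attacks one of the three equivalent, triply activated ring carbons and the aluminium-chelated acyl group then deactivates the ring against a second acylation; the acid chloride is made without base so that no ketene can form, and the (R)-centre of 7 should pass unchanged into 9 (enantiomeric purity to be checked by HPLC on a chiral phase).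

Step 4
Reactants: 5 6-ethyl-4-hydroxy-5-methyl-2H-pyran-2-one (two molecules); 9 (R)-2-methyl-1-(2,4,6-trihydroxyphenyl)butan-1-one
Product: 13 (2R)-1-{3,5-bis[(6-ethyl-4-hydroxy-5-methyl-2-oxo-2H-pyran-3-yl)methyl]-2,4,6-trihydroxyphenyl}-2-methylbutan-1-one (CNP0174567.1), via pyrone Mannich salt 10 (not isolated), via 3-methylidenepyran-2,4-dione 11 (not isolated), via singly bridged adduct 12 (not isolated)
Conditions: 5 (2.3 equiv), N,N-dimethylmethyleneiminium iodide (2.3 equiv), MeCN, rt; then 9 (1.0 equiv), 60 °C; dilute HCl work-up
Reagents that add atoms: N,N-dimethylmethyleneiminium iodide, C=[N+](C)C.[I-]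
Why: The iminium salt aminomethylates the pyrone at C3, its only free ring carbon and the carbon of a vinylogous acid (Mannich reaction), so that its CH2 carbon becomes the bridge, and the salt 10 loses dimethylammonium iodide on warming to give the 3-methylidenepyran-2,4-dione 11, a doubly activated acceptor that corresponds to an ortho-quinone methide; the two free carbons of ring A in 9, each flanked by two hydroxyl groups, add to it one after the other (Michael-type Friedel–Crafts alkylation) and tautomerisation restores both aromatic rings, first in 12 and then in 13. The closest known reaction is the one-flask methylene coupling of a 4-hydroxy-2-pyrone with an acylphloroglucinol through such a methylenepyrandione, run here twice on the same ring A. No ring is closed and no stereocentre is formed; the (R)-centre lies beside a hydrogen-bonded aryl ketone and should not enolise in the weakly acidic ammonium iodide medium. The step needs cross-coupling over homo-coupling and a complete second bridging: 5 is converted fully into 10 before 9 is added, so that no free pyrone is left to intercept 11, ring A offers exactly two free carbons and the pyrone none besides C3 (C5 carries the methyl group), and a small excess of 10 drives 12 on to 13. O-Alkylation of a phenol or of the pyrone hydroxyl is reversible (retro-Michael), so such adducts should drain to the C-bridged product.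

**Compound list**

1 | pentan-3-one | CCC(=O)CC | starting material
2 | 3-(trimethylsilyloxy)pent-2-ene (E/Z mixture) | CC=C(CC)O[Si](C)(C)C | intermediate
3 | malonyl dichloride (propanedioyl dichloride) | O=C(Cl)CC(Cl)=O | starting material
4 | 4-methyl-3,5-dioxoheptanoyl chloride (racemic, formed in the flask) | CCC(=O)C(C)C(=O)CC(Cl)=O | intermediate
5 | 6-ethyl-4-hydroxy-5-methyl-2H-pyran-2-one | CCc1oc(=O)cc(O)c1C | intermediate
6 | phloroglucinol (benzene-1,3,5-triol) | Oc1cc(O)cc(O)c1 | starting material
7 | (R)-2-methylbutanoic acid | CC[C@@H](C)C(O)=O | starting material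
8 | (R)-2-methylbutanoyl chloride (formed in the flask) | CC[C@@H](C)C(Cl)=O | intermediate
9 | (R)-2-methyl-1-(2,4,6-trihydroxyphenyl)butan-1-one | CC[C@@H](C)C(=O)c1c(O)cc(O)cc1O | intermediate
10 | 3-[(dimethylamino)methyl]-6-ethyl-4-hydroxy-5-methyl-2H-pyran-2-one hydroiodide (formed in the flask) | CCc1oc(=O)c(C[NH+](C)C)c(O)c1C.[I-] | intermediate
11 | 6-ethyl-5-methyl-3-methylidene-2H-pyran-2,4(3H)-dione (formed in the flask) | CCC1=C(C)C(=O)C(=C)C(=O)O1 | intermediate
12 | (2R)-1-{3-[(6-ethyl-4-hydroxy-5-methyl-2-oxo-2H-pyran-3-yl)methyl]-2,4,6-trihydroxyphenyl}-2-methylbutan-1-one (formed in the flask) | CC[C@@H](C)C(=O)c1c(O)cc(O)c(Cc2c(O)c(C)c(CC)oc2=O)c1O | intermediate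
13 | (2R)-1-{3,5-bis[(6-ethyl-4-hydroxy-5-methyl-2-oxo-2H-pyran-3-yl)methyl]-2,4,6-trihydroxyphenyl}-2-methylbutan-1-one (CNP0174567.1) | CCc1oc(=O)c(Cc2c(O)c(Cc3c(O)c(C)c(CC)oc3=O)c(O)c(C(=O)[C@H](C)CC)c2O)c(O)c1C | target

**Step count and risks**

Total step count: 4. Longest linear sequence: 3 steps (1 → 2 → 5 → 13, steps 1, 2 and 4); step 3 is a one-step branch.

Steps most likely to fail:

First, step 4. The acceptor 11 may be drained by self-condensation with any unreacted pyrone, the second bridging may stall at the singly bridged stage, or acid and heat may cause cyclodehydration between a ring A hydroxyl and the pyrone C4 hydroxyl. The fallback inverts the roles, so that ring A carries both C1 units. Setting out from 9, aqueous formaldehyde and morpholine (EtOH, rt) would give the isolable bis(Mannich base) (R)-2-methyl-1-[2,4,6-trihydroxy-3,5-bis(morpholin-4-ylmethyl)phenyl]butan-1-one F1. Heating F1 with 5 (2.2 equiv) in dioxane at 90 °C would expel morpholine twice and let C3 of the pyrone add to each benzylic carbon, coming back to the route at 13. In F1 every ring A carbon is substituted and no pyrone-derived acceptor exists, so neither homo-coupling is possible.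

Second, step 3. The (R)-centre may erode through enolisation of the AlCl3-bound acylium ion or aryl ketone, and the acylation may run on to a second acylation or stop at O-acylation. The fallback replaces the electrophilic aromatic substitution by addition of an aryllithium to an amide; it sets out from 6 and 7 and comes back to the route at 9. Phloroglucinol 6 would be protected (MeOCH2Cl, iPr2NEt, CH2Cl2) as 1,3,5-tris(methoxymethoxy)benzene F2, and 7 would be converted (1,1'-carbonyldiimidazole, then MeONHMe·HCl) into (R)-N-methoxy-N,2-dimethylbutanamide F3. Lithiation of F2 between two acetal oxygens (n-BuLi, THF, 0 °C) would give [2,4,6-tris(methoxymethoxy)phenyl]lithium F4, whose addition to F3 at −78 °C stops at the ketone stage and would give (R)-2-methyl-1-[2,4,6-tris(methoxymethoxy)phenyl]butan-1-one F5 without any acylium ion. HCl in MeOH at rt would then remove the three acetals to give 9.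

Third, step 2. Malonyl dichloride may self-condense through its chlorocarbonylketene or acylate the enol ether on oxygen, so that little pyrone forms. The fallback closes the ring by lactonisation of an open-chain triketide; it sets out from 1 and comes back to the route at 5. Acetylation of 1 at the α-carbon (Ac2O, BF3·2AcOH, rt; then aq. NaOAc, reflux) would give 3-methylhexane-2,4-dione F6, and LiN(iPr)2 (2.1 equiv, THF, 0 °C) would convert it, by kinetic deprotonation of the terminal methyl group, into the dilithium dianion of 3-methylhexane-2,4-dione F7. Carboxylation of the terminal methyl carbon of F7 by CO2, with cold acidic work-up, would give 4-methyl-3,5-dioxoheptanoic acid F8. 1,1'-Carbonyldiimidazole in THF would then activate the acid and let the enol oxygen close O1–C2 to give 5.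

**Further compounds**

F1 | step 4 | (R)-2-methyl-1-[2,4,6-trihydroxy-3,5-bis(morpholin-4-ylmethyl)phenyl]butan-1-one | CC[C@@H](C)C(=O)c1c(O)c(CN2CCOCC2)c(O)c(CN2CCOCC2)c1O
F2 | step 3 | 1,3,5-tris(methoxymethoxy)benzene | COCOc1cc(OCOC)cc(OCOC)c1
F3 | step 3 | (R)-N-methoxy-N,2-dimethylbutanamide | CC[C@@H](C)C(=O)N(C)OC
F4 | step 3 | [2,4,6-tris(methoxymethoxy)phenyl]lithium | [Li]c1c(OCOC)cc(OCOC)cc1OCOC
F5 | step 3 | (R)-2-methyl-1-[2,4,6-tris(methoxymethoxy)phenyl]butan-1-one | CC[C@@H](C)C(=O)c1c(OCOC)cc(OCOC)cc1OCOC
F6 | step 2 | 3-methylhexane-2,4-dione (racemic) | CCC(=O)C(C)C(C)=O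
F7 | step 2 | dilithium dianion of 3-methylhexane-2,4-dione | [Li+].[Li+].C=C([O-])C(C)=C([O-])CC
F8 | step 2 | 4-methyl-3,5-dioxoheptanoic acid (racemic) | CCC(=O)C(C)C(=O)CC(O)=O
A1 | direct plan | (R)-2,4,6-trihydroxy-5-(2-methylbutanoyl)benzene-1,3-dicarbaldehyde | CC[C@@H](C)C(=O)c1c(O)c(C=O)c(O)c(C=O)c1O
A2 | direct plan | (2R)-1-[2,4,6-tris(benzyloxy)-3,5-bis(bromomethyl)phenyl]-2-methylbutan-1-one | CC[C@@H](C)C(=O)c1c(OCc2ccccc2)c(CBr)c(OCc2ccccc2)c(CBr)c1OCc1ccccc1
A3 | direct plan | tert-butyl 3-oxohept-4-ynoate | CCC#CC(=O)CC(=O)OC(C)(C)C
A4 | direct plan | di-tert-butyl 2,2'-{[2,4,6-tris(benzyloxy)-5-[(2R)-2-methylbutanoyl]-1,3-phenylene]bis(methylene)}bis(3-oxohept-4-ynoate) (epimer mixture at both C2 centres) | CC[C@@H](C)C(=O)c1c(OCc2ccccc2)c(CC(C(=O)OC(C)(C)C)C(=O)C#CCC)c(OCc2ccccc2)c(CC(C(=O)OC(C)(C)C)C(=O)C#CCC)c1OCc1ccccc1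
A5 | direct plan | (2R)-1-{2,4,6-tris(benzyloxy)-3,5-bis[(6-ethyl-4-hydroxy-2-oxo-2H-pyran-3-yl)methyl]phenyl}-2-methylbutan-1-one | CC[C@@H](C)C(=O)c1c(OCc2ccccc2)c(Cc2c(O)cc(CC)oc2=O)c(OCc2ccccc2)c(Cc2c(O)cc(CC)oc2=O)c1OCc1ccccc1
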